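## Analysis of the target

Target 36 is a germacranolide: a ten-membered carbocycle C1–C10 (C14 methyl on C10, C15 exocyclic methylene on C4) fused across C6–C7 to an α-methylene-γ-butyrolactone (O6–C12(=O)–C11(=C13)). It carries a methacrylate on O8, a free hydroxyl on C5 and two epoxides (C1–C10 and C2–C3). The eight stereocentres are (1R,2S,3S,5R,6S,7R,8S,10R). In α/β terms the epoxide oxygen is β at C1 and α at C10 (the pattern of an E C1=C10 alkene oxidised from outside the ring) and α at C2 and C3 (a Z alkene). O5, O6 and O8 are all α and C11 on C7 is β, so the lactone is trans-fused. The sensitive groups are two Michael acceptors, a base-labile ester, and a bis-epoxide whose C3 carbon is allylic to the C4 methylene; acid, strong base and strong nucleophiles are therefore excluded late in the route. The real difficulty is the medium ring: ten-membered rings resist end-to-end closure, and this one needs an E trisubstituted alkene next to a Z alkene and oxygenated centres at C5, C6 and C8. The plan rests on one feature. With the epoxides taken back to alkenes and C6 at the ketone level, C6(=O)–C7–C8–C9–C10=C1 is a cyclodec-5-enone unit, and C1, C2=C3, C4, C5, C6 fit a cyclohexene. A six-membered ring C1–C6 can then be enlarged by the four atoms C7–C10 in a [3,3] shift that breaks C1–C6.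

## Retrosynthetic reasoning

**36 ⇒ 35 ⇒ 34 ⇒ 33 (O5–benzyl and O8–acyl bonds).** The C5 hydroxyl is unmasked last, by neutral oxidative cleavage of the 4-methoxybenzyl (PMB) ether of 35; acid, base or fluoride would each endanger the epoxides or the acrylate units. The methacrylate is cut next: 34 is the C8 alcohol, freed from the 3,4-dimethoxybenzyl (DMB) ether of 33. DMB is cleaved faster than PMB by the same quinone oxidant, so O8 and O5 can be told apart. A benzyl-type ether is wanted on O5 because two earlier steps rely on O5 as a chelating donor.

**33 ⇒ 32 ⇒ 31 (four epoxide C–O bonds).** Both epoxides are taken back to alkenes of the triene 31, the strained trisubstituted E alkene first. Oxidation after lactone methylenation avoids exposing epoxides to a lactone enolate. The forward reactions must pick C1=C10 and C2=C3 over the C4=C15 methylene and attack the right faces: the outer face of the E alkene in the conformation of a trans-6,12-lactonised germacrene, and the α face of the Z alkene under catalyst control.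

**31 ⇒ 29 ⇒ 27 ⇒ 26 ⇒ 25 (C11=C13, O6–C12, C6–H).** The methylene group is removed (Mannich base 29, lactone 27), the lactone opened to hydroxy ester 26, and C6 returned to the ketone 25. This places a carbonyl at C6 and an acetate arm on C7, the pattern an enolate alkylation can deliver. The reduction of 25 must give 6α-OH, which is anti to O5 and 1,3-syn to O8. Chelation of the C6 carbonyl to either neighbouring ether oxygen predicts exactly this face, which is why both are benzyl-type ethers.

**25 ⇒ 21 + 22 (C8–C9 and C7–C11; C1–C6 re-formed).** This is the key disconnection. Cutting C7–C11 gives the C6=C7 enolate and tert-butyl iodoacetate 22; a retro-[3,3] shift then contracts the ring to the cyclohexenol 21. The cut is made here because it replaces a ten-membered closure by a ring expansion. The same event fixes the E C1=C10 geometry, carries the Z C2=C3 alkene over from the six-membered ring, creates C8 from the enol ether geometry and leaves a regiodefined enolate for the C7 branch. The forward step must run through one chair and must alkylate before the β-alkoxy enolate eliminates or equilibrates.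

**21 ⇒ 20 ⇒ 19 ⇒ 12 + 16; 16 ⇒ 13 + 14.** The C2=C3 alkene of 21 is formed last, by elimination of the allylic benzoate 20. With both alkenes next to a C6 carbonyl the ring would be two proton shifts from a phenol, so the diene is made only after C6 is quaternary. The Z enol ether comes from the ynol ether 19, and the C6–C7 bond from addition of the alkoxyacetylide derived from 16 to ketone 12. That addition must put the new carbon trans to both O5 and the isopropenyl group; chelation between the carbonyl and the equatorial O5 ether directs it so. The dichlorovinyl ether 16 comes from alcohol 13 and trichloroethylene 14.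

**12 ⇒ 11 ⇒ 10 ⇒ 9 ⇒ 8 ⇒ 6 ⇒ 5 ⇒ 4 ⇒ 3 ⇒ 1.** The ketone 12 is (S)-carvone 1 with three changes: the carvone carbonyl reduced to the C5 ether, the α′ carbon oxidised to the C6 carbonyl, and the ring alkene turned into the C4 methylene with a leaving group on C3. The C1 centre of 1 has the configuration needed and is kept. The order is dictated by reactivity. C6 can only be oxidised through the enolate of 1 (3, protected as 4). The enone is then reduced (5), and the free C5 hydroxyl directs epoxidation to the ring alkene (6) before it is etherified (8). The epoxide is opened to the exocyclic allylic alcohol 9 and inverted to the axial benzoate 10. Desilylation (11) and oxidation give 12.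

## Alternatives that were turned down

**Alternative 1:** three-component conjugate addition and Mannich trapping on a butenolide. The disconnection cuts C7–C8 and C11–C13 of the lactone. In the forward step the lithiated dithiane A3 (C8 as a masked carbonyl, with the C9–C2 chain) adds to C7 of the butenolide A2 and the lactone enolate is trapped at C11 by Eschenmoser's salt, giving A1. For it: the addition goes anti to the C6 substituent and the trap anti to the new C7 branch, so the C6/C7/C11 relationship is set by a rigid five-membered ring. Three fragments are joined in one flask and the latent methylene is in place. On C7 control it is stronger than the chosen route, which relies on the conformation of a ten-membered enolate. Against it: no ring closes. After A1 the ten-membered ring must still be made by an end-to-end closure on the C2–C5 side, with the Z C2=C3 alkene, the C4 methylene and the C5 centre all still to be built, and the dithiane must become an 8α alcohol. The step count after the key step is therefore high, and the hardest problem, the medium ring, is untouched. The chosen strategy makes the ring and both alkene geometries in one step.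

**Alternative 2:** late carbonylative closure of the methylene lactone. The disconnection cuts C11–C12 and C12–O6. In the forward step Pd(PPh3)4 (zerovalent palladium) under CO inserts into a C7 1-iodoalkenyl group and the acylpalladium is captured by the free C6 hydroxyl, giving A4. For it: the α-methylene lactone appears in one neutral step with no enolate chemistry, where the chosen route needs alkylation, reduction, lactonisation and a two-step methylenation. On that point it is clearly more economical. Against it: it is an end-game tactic only. The ten-membered triene with C5, C6, C7, C8 set and a 1-iodovinyl branch on C7 must already exist, and the alternative offers no way to make it. Oxidative addition must also compete with a conjugated triene, an allylic C5 ether and a methacrylate under CO. The chosen strategy answers the ring question, and its enolate forms C7–C11 in the ring-forming step.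

**Alternative 3:** chromium-mediated closure at C1–C2 with the epoxide oxygen placed first. The disconnection cuts C1–C2. In the forward step CrCl2 (divalent chromium) with catalytic NiCl2 adds a Z alkenyl iodide terminus (C2) to an aldehyde terminus (C1) and closes the ring, giving A5. For it: the reaction tolerates lactone and ester, keeps the Z geometry, and lets the C1–C10 epoxide be made by displacement from a fixed C10 centre rather than by facial selection. On that point it is stronger than the chosen route. Against it: it is a direct ten-membered closure with the entropic and transannular cost the chosen route avoids. The C1 carbinol must come out as one specific epimer with no evident control element. The open chain needs five stereocentres, including the quaternary C10 and the complete lactone, before the key step. The C2–C3 epoxide still depends on facial selectivity, and two acrylate units are exposed to a stoichiometric reducing metal. The chosen route reaches its key step from a rigid six-membered precursor and forms the ring, two bonds and two stereocentres at once.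

Key step: step 14

Remark on the chemistry: ring atoms of every intermediate carry the germacrane numbers they have in 36. α/β refer to the ring viewed with C1→C10 anticlockwise and β towards the viewer. PMB = 4-methoxybenzyl (on O5), DMB = 3,4-dimethoxybenzyl (on O8).

## Route

Step 1
Reactants: 1 (S)-carvone
Product: 3 trans-6-hydroxycarvone (C6 hydroxyl anti to the C1 isopropenyl group), via potassium dienolate 2 (not isolated)
Conditions: KHMDS, THF, −78 °C; then 2-(phenylsulfonyl)-3-phenyloxaziridine, −78 °C; aq. NH4Cl
Reagents that add atoms: 2-(phenylsulfonyl)-3-phenyloxaziridine, O=S(=O)(c1ccccc1)N1OC1c1ccccc1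
Why: Kinetic deprotonation of the enone takes the α′ proton at C6, and electrophilic enolate hydroxylation by the oxaziridine occurs anti to the neighbouring isopropenyl group. The new C6 centre is only a handle and becomes the C6 carbonyl in step 9.

Step 2
Reactants: 3 trans-6-hydroxycarvone
Product: 4 6-O-triisopropylsilyl ether of 3
Conditions: i-Pr3SiOTf, 2,6-lutidine, CH2Cl2, −78 → 0 °C
Reagents that add atoms: triisopropylsilyl trifluoromethanesulfonate, CC(C)[Si](OS(=O)(=O)C(F)(F)F)(C(C)C)C(C)C
Why: Silylation of a secondary alcohol. The bulky silyl group is chosen because it should not migrate to the neighbouring oxygen under the basic etherification of step 5 and is later removed by fluoride beside a benzyl-type ether and a benzoate.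

Step 3
Reactants: 4 silyl ether
Product: 5 allylic alcohol with C5–OH cis to the C1 isopropenyl group and trans to O6
Conditions: NaBH4, CeCl3·7H2O, MeOH, −78 → −20 °C
Reagents that add atoms: none
Why: Luche 1,2-reduction. Hydride adds axially to the half-chair with the C1 and C6 substituents equatorial, as in the reduction of carvone to cis-carveol, and gives the equatorial C5 alcohol. This is the C5 centre of the target.

Step 4
Reactants: 5 allylic alcohol
Product: 6 3,4-epoxide with the epoxide oxygen cis to C5–OH
Conditions: VO(acac)2 (2 mol%), t-BuOOH, CH2Cl2, 0 °C → rt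
Reagents that add atoms: tert-butyl hydroperoxide, CC(C)(C)OO
Why: Hydroxyl-directed epoxidation of an allylic alcohol. Only the C3=C4 alkene next to the free hydroxyl reacts, the isopropenyl group is left alone, and oxygen is delivered syn to C5–OH.

Step 5
Reactants: 6 epoxy alcohol
Product: 8 5-O-(4-methoxybenzyl) ether of 6, via sodium alkoxide 7 (not isolated)
Conditions: NaH, 4-methoxybenzyl bromide, Bu4NI (cat.), THF/DMF, 0 °C → rt
Reagents that add atoms: 4-methoxybenzyl bromide, COc1ccc(CBr)cc1
Why: Williamson etherification. The alkoxide lies on the same face as the epoxide oxygen and so cannot open it by Payne rearrangement. The PMB ether is chosen as a chelating donor for steps 11 and 15 and for its neutral removal at the end.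

Step 6
Reactants: 8 epoxy ether
Product: 9 exocyclic allylic alcohol (C4=C15 methylene, C3–OH cis to O5)
Conditions: Et2Al(TMP) (made in the flask from Et2AlCl and LiTMP), toluene, 0 °C
Reagents that add atoms: none
Why: Base-induced isomerisation of an epoxide to an allylic alcohol. Aluminium binds the epoxide oxygen and the amide removes a syn proton from the least hindered β carbon, the C15 methyl, opening the C4–O bond. C3 keeps the configuration of the epoxide.

Step 7
Reactants: 9 allylic alcohol
Product: 10 3-benzoate with inverted C3 (benzoyloxy trans to O5)
Conditions: PhCO2H, PPh3, DIAD, THF, 0 °C → rt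
Reagents that add atoms: benzoic acid, OC(=O)c1ccccc1
Why: Mitsunobu esterification with inversion. The benzoate becomes axial and thus aligned with the C4=C15 π system for the ionisation in step 13, and it protects O3 through steps 8 to 12. Any SN2′ benzoate on C15 would lead to the same allyl complex.

Step 8
Reactants: 10 silyl ether benzoate
Product: 11 6-alcohol
Conditions: Bu4NF, AcOH, THF, rt → 40 °C
Reagents that add atoms: none
Why: Fluoride cleavage of the silyl ether, buffered with acetic acid so that the benzoate is not touched; the PMB ether is inert.

Step 9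
Reactants: 11 alcohol
Product: 12 6-ketone (C5 OPMB, C4 methylene, C3 axial benzoate, C1 isopropenyl)
Conditions: Dess–Martin periodinane, NaHCO3, CH2Cl2, 0 °C → rt
Reagents that add atoms: none
Why: Buffered periodinane oxidation of a secondary alcohol under near-neutral conditions, so the α-alkoxy β,γ-unsaturated ketone is not isomerised. The cis arrangement of the equatorial C5 and C1 substituents is also the thermodynamic one.

Step 10
Reactants: 13 3,4-dimethoxybenzyl alcohol; 14 trichloroethylene
Product: 16 (E)-1,2-dichlorovinyl 3,4-dimethoxybenzyl ether, via potassium alkoxide 15 (not isolated)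
Conditions: KH, THF, 0 °C; then 14, −50 °C → rt
Reagents that add atoms: none
Why: The alkoxide removes HCl from trichloroethylene and adds to the dichloroacetylene so formed (addition–elimination). This is the standard entry to alkoxyacetylide precursors.

Step 11
Reactants: 12 ketone; 16 dichlorovinyl ether
Product: 19 tertiary propargylic alcohol (alkoxyethynyl group on C6 trans to O5 and to the isopropenyl group), via lithium alkoxyacetylide 17 (not isolated), via alkynylcerium dichloride 18 (not isolated)
Conditions: 16, n-BuLi (2.2 equiv), THF, −78 → −40 °C; CeCl3 (anhydrous), −78 °C; then 12, −78 °C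
Reagents that add atoms: none
Why: n-BuLi converts 16 into the acetylide by elimination and chlorine–lithium exchange; the organocerium reagent adds to the enolisable ketone without deprotonating it. Cerium bridges the carbonyl and the equatorial O5 ether (Cram chelate), so attack comes from the H5 side, anti to C4. This sets C6 with OH cis to O5 and the new carbon trans to the isopropenyl group.

Step 12
Reactants: 19 ynol ether
Product: 20 (Z)-enol ether
Conditions: H2 (1 atm), Pd/CaCO3 poisoned with Pb(OAc)2 (Lindlar catalyst), quinoline, EtOAc, 0 °C
Reagents that add atoms: none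
Why: Syn semi-hydrogenation of the alkyne gives the Z enol ether; the poisoned catalyst leaves the 1,1-disubstituted alkenes, the benzyl-type ethers and the allylic benzoate alone. The step is run cold and at once because benzyl-type alkynyl ethers rearrange on warming.

Step 13
Reactants: 20 allylic benzoate
Product: 21 oxy-Cope precursor (cyclohex-2-en-6-ol with C1 isopropenyl, C4 methylene, C5 OPMB and C6 (Z)-2-(DMB-oxy)vinyl)
Conditions: Pd(PPh3)4 (5 mol%, zerovalent palladium), Et3N, THF, 65 °C
Reagents that add atoms: none
Why: Palladium-catalysed 1,4-elimination of an allylic ester (Tsuji–Trost-type ionisation, then β-hydride elimination). The exocyclic allyl complex has β hydrogens only on C2, so only the C2=C3/C4=C15 diene can form. The tertiary hydroxyl is on the palladium face and cannot capture the allyl unit.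

Step 14
Reactants: 21 oxy-Cope precursor; 22 tert-butyl iodoacetate
Product: 25 ten-membered keto ester (6-ketone, 1(10)E,2Z,4(15)-triene, 5α-OPMB, 7β-CH2CO2t-Bu, 8α-ODMB), via potassium alkoxide 23 (not isolated), via potassium enolate 24 (not isolated)
Conditions: KH, 18-crown-6, THF, 0 °C → rt; then −78 °C, 22, → −40 °C; aq. NH4Cl
Reagents that add atoms: none
Why: KH gives the alkoxide 23, whose oxyanion accelerates a [3,3]-sigmatropic shift (anionic oxy-Cope rearrangement, the known ring expansion of trans-1,2-dialkenylcyclohexanols to (E)-cyclodec-5-enones): C8–C9 forms as C1–C6 breaks, and the enolate 24 is then C-alkylated by 22 (C7–C11). The ten-membered ring is not closed end to end; it arises by four-atom enlargement through a chair transition state fused to the cyclohexene, with the enol ether and isopropenyl groups both equatorial (they are trans on C6 and C1). The chair puts C2 anti to C9, which gives the E C1=C10 alkene; the Z C2=C3 alkene is inherited; and the Z enol ether places the alkoxy group pseudo-axial, which fixes C8 with oxygen α. C7 is set in the alkylation: above 0 °C the enolate unit can turn through the ring, and the conformer with H8 eclipsing the enolate C–O bond and the O5 ether perpendicular to the C4 methylene exposes the face that puts C11 β; C7 stays α to the ketone and so remains epimerisable. The step needs the [3,3] shift through C9=C10 rather than a [1,3] shift or a shift through the C4=C15 or C2=C3 alkene; only C7=C8 and C9=C10 sit gauche on adjacent carbons, and the doubly allylic C1 makes C1–C6 the weakest bond β to the oxyanion. It also needs C-alkylation without loss of the C8 alkoxide from the β-alkoxy enolate; a soft primary iodide is used at −78 °C, and in the relaxed enolate the C8–O bond lies near the enolate plane, poorly aligned for E1cB elimination. The enolate is regiodefined (C6=C7) by the rearrangement and is quenched before proton transfer can move it towards C5.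

Step 15
Reactants: 25 keto ester
Product: 26 6α-hydroxy ester
Conditions: Zn(BH4)2, Et2O, −30 °C
Reagents that add atoms: none
Why: Chelation-controlled reduction. Zinc ties the carbonyl oxygen to the α ether on C5 (and can also reach the β ether on C8), and hydride comes from the outer, H5 side. Both chelates predict the 5,6-anti and 6,8-syn alcohol, that is 6α-OH.

Step 16
Reactants: 26 hydroxy ester
Product: 27 trans-fused lactone (6α,12-olide)
Conditions: KOt-Bu (0.2 equiv), THF, 0 °C → rt
Reagents that add atoms: none
Why: Base-catalysed intramolecular transesterification (5-exo-trig) of the C6 alkoxide onto the tert-butyl ester. Acid is avoided because the C5 ether is allylic to a conjugated triene.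

Step 17
Reactants: 27 lactone
Product: 29 11-(dimethylaminomethyl) lactone, via lithium lactone enolate 28 (not isolated)
Conditions: LDA, THF, −78 °C; then Me2N=CH2 iodide (Eschenmoser's salt), −78 → 0 °C
Reagents that add atoms: dimethylmethyleneammonium iodide, C[N+](C)=C.[I-]
Why: Mannich reaction of the lactone enolate; C11 is the only acidic position and no leaving group is β to it. The iminium ion should add anti to the C8 branch on C7, but the C11 centre is lost in step 18.

Step 18
Reactants: 29 Mannich base
Product: 31 α-methylene lactone triene, via trimethylammonium iodide 30 (not isolated)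
Conditions: MeI, CH2Cl2, rt; then aq. NaHCO3, EtOAc, rt
Reagents that add atoms: none
Why: Quaternisation followed by E1cB elimination of trimethylamine gives the C11=C13 methylene under conditions too mild to affect the triene or the benzyl-type ethers.

Step 19
Reactants: 31 triene
Product: 32 1β,10α-epoxide
Conditions: mCPBA (1.05 equiv), NaHCO3, CH2Cl2, −40 → 0 °C
Reagents that add atoms: 3-chloroperoxybenzoic acid, O=C(OO)c1cccc(Cl)c1
Why: Peracid epoxidation takes the most electron-rich and most strained alkene, the E trisubstituted C1=C10. Attack is from outside the ring on the conformer usual for trans-6,12-lactonised germacra-1(10)-enes (C14 on the β face), which gives oxygen β at C1 and α at C10. The methylene lactone is too electron-poor to react.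

Step 20
Reactants: 32 mono-epoxide
Product: 33 1β,10α:2α,3α-bis-epoxide
Conditions: (S,S)-(salen)MnCl (C36H52ClMnN2O2, trivalent manganese; 10 mol%), N-methylmorpholine N-oxide, mCPBA, CH2Cl2, −78 °C
Reagents that add atoms: 3-chloroperoxybenzoic acid, O=C(OO)c1cccc(Cl)c1
Why: Jacobsen–Katsuki epoxidation. The catalyst is selective for cis-disubstituted alkenes conjugated to another π system, so it takes C2=C3 and leaves the 1,1-disubstituted C4=C15 methylene. The (S,S) ligand is the one that delivers oxygen to the face giving (2S,3S), and ring constraint prevents cis-to-trans leakage.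

Step 21
Reactants: 33 bis-epoxide
Product: 34 8α-alcohol
Conditions: DDQ (1.1 equiv), CH2Cl2/pH 7 buffer, 0 °C
Reagents that add atoms: none
Why: Oxidative cleavage of a benzyl-type ether by hydride abstraction. The more electron-rich DMB ether reacts faster than the PMB ether on O5, and the buffered neutral medium spares the epoxides.

Step 22
Reactants: 34 alcohol
Product: 35 8-O-methacrylate (O5 still PMB)
Conditions: methacrylic anhydride, Et3N, DMAP (cat.), CH2Cl2, 0 °C
Reagents that add atoms: methacrylic anhydride, C=C(C)C(=O)OC(=O)C(C)=C
Why: DMAP-catalysed acylation of the only free hydroxyl. The anhydride is used instead of the acid chloride so that no chloride is present to open the epoxides.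

Step 23
Reactants: 35 PMB ether
Product: 36 target
Conditions: DDQ (2 equiv), CH2Cl2/pH 7 buffer, rt
Reagents that add atoms: none
Why: Oxidative removal of the PMB ether under neutral conditions frees the C5 hydroxyl. No acid, base or fluoride is needed in the presence of the epoxides, the methacrylate and the methylene lactone.

## Compound list

1 | (S)-carvone | CC1=CC[C@@H](CC1=O)C(C)=C | starting material
2 | potassium cross-conjugated dienolate of 1 (O–C5=C6) | CC1=CC[C@@H](C=C1[O-])C(C)=C.[K+] | intermediate
3 | trans-6-hydroxycarvone (C6–OH anti to the C1 isopropenyl group) | O[C@H]1C(=O)C(C)=CC[C@@H]1C(C)=C | intermediate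
4 | 6-O-triisopropylsilyl ether of 3 | CC(C)[Si](C(C)C)(C(C)C)O[C@H]1C(=O)C(C)=CC[C@@H]1C(C)=C | intermediate
5 | 5-alcohol of 4 (C5–OH cis to isopropenyl, trans to O6) | CC(C)[Si](C(C)C)(C(C)C)O[C@H]1[C@H](O)C(C)=CC[C@@H]1C(C)=C | intermediate
6 | 3,4-epoxide of 5 (epoxide oxygen cis to C5–OH) | CC(C)[Si](C(C)C)(C(C)C)O[C@H]1[C@H](O)[C@]2(C)O[C@@H]2C[C@@H]1C(C)=C | intermediate
7 | sodium C5-alkoxide of 6 | CC(C)[Si](C(C)C)(C(C)C)O[C@H]1[C@H]([O-])[C@]2(C)O[C@@H]2C[C@@H]1C(C)=C.[Na+] | intermediate
8 | 5-O-PMB ether of 6 | CC(C)[Si](C(C)C)(C(C)C)O[C@H]1[C@H](OCc2ccc(OC)cc2)[C@]3(C)O[C@@H]3C[C@@H]1C(C)=C | intermediate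
9 | exocyclic allylic alcohol (C4 methylene, C3–OH cis to O5, C5 OPMB, C6 OTIPS) | CC(C)[Si](C(C)C)(C(C)C)O[C@H]1[C@H](OCc2ccc(OC)cc2)C(=C)[C@H](O)C[C@@H]1C(C)=C | intermediate
10 | 3-benzoate with inverted C3 (benzoyloxy trans to O5) | CC(C)[Si](C(C)C)(C(C)C)O[C@H]1[C@H](OCc2ccc(OC)cc2)C(=C)[C@@H](OC(=O)c2ccccc2)C[C@@H]1C(C)=C | intermediate
11 | 6-alcohol (10 without the silyl group) | O[C@H]1[C@H](OCc2ccc(OC)cc2)C(=C)[C@@H](OC(=O)c2ccccc2)C[C@@H]1C(C)=C | intermediate
12 | 6-ketone (C5 OPMB, C4 methylene, C3 benzoate, C1 isopropenyl) | O=C1[C@H](OCc2ccc(OC)cc2)C(=C)[C@@H](OC(=O)c2ccccc2)C[C@@H]1C(C)=C | intermediate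
13 | 3,4-dimethoxybenzyl alcohol | COc1ccc(CO)cc1OC | starting material
14 | trichloroethylene | ClC=C(Cl)Cl | starting material
15 | potassium 3,4-dimethoxybenzyl oxide | COc1ccc(C[O-])cc1OC.[K+] | intermediate
16 | (E)-1,2-dichlorovinyl 3,4-dimethoxybenzyl ether | COc1ccc(COC(/Cl)=C\Cl)cc1OC | intermediate
17 | lithium (3,4-dimethoxybenzyloxy)acetylide | COc1ccc(COC#C[Li])cc1OC | intermediate
18 | [(3,4-dimethoxybenzyloxy)ethynyl]cerium dichloride | COc1ccc(COC#C[Ce](Cl)Cl)cc1OC | intermediate
19 | tertiary propargylic alcohol (C6–OH cis to O5 and isopropenyl; DMB-oxyethynyl trans) | COc1ccc(COC#C[C@@]2(O)[C@H](OCc3ccc(OC)cc3)C(=C)[C@@H](OC(=O)c3ccccc3)C[C@@H]2C(C)=C)cc1OC | intermediate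
20 | (Z)-enol ether benzoate | COc1ccc(CO/C=C\[C@@]2(O)[C@H](OCc3ccc(OC)cc3)C(=C)[C@@H](OC(=O)c3ccccc3)C[C@@H]2C(C)=C)cc1OC | intermediate
21 | oxy-Cope precursor: cyclohex-2-en-6-ol with C1 isopropenyl, C4 methylene, C5 OPMB, C6 (Z)-2-(DMB-oxy)vinyl | COc1ccc(CO/C=C\[C@@]2(O)[C@H](OCc3ccc(OC)cc3)C(=C)C=C[C@@H]2C(C)=C)cc1OC | intermediate
22 | tert-butyl iodoacetate | CC(C)(C)OC(=O)CI | starting material
23 | potassium alkoxide of 21 | COc1ccc(CO/C=C\[C@@]2([O-])[C@H](OCc3ccc(OC)cc3)C(=C)C=C[C@@H]2C(C)=C)cc1OC.[K+] | intermediate
24 | ten-membered potassium enolate (C6=C7; 1(10)E,2Z,4(15)-triene; 5α-OPMB; 8α-ODMB) | C1/C(C)=C/C=C\C(=C)[C@@H](OCc2ccc(OC)cc2)/C([O-])=C/[C@H]1OCc3ccc(OC)c(OC)c3.[K+] | intermediate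
25 | ten-membered keto ester (6-ketone, 7β-CH2CO2t-Bu) | C1/C(C)=C/C=C\C(=C)[C@@H](OCc2ccc(OC)cc2)C(=O)[C@H](CC(=O)OC(C)(C)C)[C@H]1OCc3ccc(OC)c(OC)c3 | intermediate
26 | 6α-hydroxy ester | C1/C(C)=C/C=C\C(=C)[C@@H](OCc2ccc(OC)cc2)[C@@H](O)[C@H](CC(=O)OC(C)(C)C)[C@H]1OCc3ccc(OC)c(OC)c3 | intermediate
27 | trans-fused lactone (6α,12-olide) triene | C1/C(C)=C/C=C\C(=C)[C@@H](OCc2ccc(OC)cc2)[C@H]4OC(=O)C[C@@H]4[C@H]1OCc3ccc(OC)c(OC)c3 | intermediate
28 | lithium enolate of 27 | C1/C(C)=C/C=C\C(=C)[C@@H](OCc2ccc(OC)cc2)[C@H]4OC([O-])=C[C@@H]4[C@H]1OCc3ccc(OC)c(OC)c3.[Li+] | intermediate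
29 | 11-(dimethylaminomethyl) lactone (expected major C11 epimer) | C1/C(C)=C/C=C\C(=C)[C@@H](OCc2ccc(OC)cc2)[C@H]4OC(=O)[C@@H](CN(C)C)[C@@H]4[C@H]1OCc3ccc(OC)c(OC)c3 | intermediate
30 | trimethylammonium iodide of 29 | C1/C(C)=C/C=C\C(=C)[C@@H](OCc2ccc(OC)cc2)[C@H]4OC(=O)[C@@H](C[N+](C)(C)C)[C@@H]4[C@H]1OCc3ccc(OC)c(OC)c3.[I-] | intermediate
31 | α-methylene lactone triene | C1/C(C)=C/C=C\C(=C)[C@@H](OCc2ccc(OC)cc2)[C@H]4OC(=O)C(=C)[C@@H]4[C@H]1OCc3ccc(OC)c(OC)c3 | intermediate
32 | 1β,10α-epoxide | C1[C@@]5(C)O[C@@H]5/C=C\C(=C)[C@@H](OCc2ccc(OC)cc2)[C@H]4OC(=O)C(=C)[C@@H]4[C@H]1OCc3ccc(OC)c(OC)c3 | intermediate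
33 | 1β,10α:2α,3α-bis-epoxide | C1[C@@]5(C)O[C@@H]5[C@H]6O[C@H]6C(=C)[C@@H](OCc2ccc(OC)cc2)[C@H]4OC(=O)C(=C)[C@@H]4[C@H]1OCc3ccc(OC)c(OC)c3 | intermediate
34 | 8α-alcohol | C1[C@@]5(C)O[C@@H]5[C@H]6O[C@H]6C(=C)[C@@H](OCc2ccc(OC)cc2)[C@H]4OC(=O)C(=C)[C@@H]4[C@H]1O | intermediate
35 | 8-O-methacrylate, 5-O-PMB ether | C1[C@@]5(C)O[C@@H]5[C@H]6O[C@H]6C(=C)[C@@H](OCc2ccc(OC)cc2)[C@H]4OC(=O)C(=C)[C@@H]4[C@H]1OC(=O)C(C)=C | intermediate
36 | ACon1_002091, (1R,2S,3S,5R,6S,7R,8S,10R)-1,10:2,3-diepoxy-5-hydroxy-8-methacryloyloxygermacra-4(15),11(13)-dien-6,12-olide | C=C(C)C(=O)O[C@H]1C[C@@]2(C)O[C@@H]2[C@H]2O[C@H]2C(=C)[C@@H](O)[C@H]2OC(=O)C(=C)[C@@H]21 | target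

## Step count and least certain steps

Total: 23 steps. Longest linear sequence: 22 steps from 1 (steps 1–9 and 11–23); step 10 is the one-step branch from 13 and 14.

**Step 14 (key step).** The most likely failures are β-elimination of the C8 alkoxide from the potassium enolate while it waits for the electrophile, and alkylation on the wrong face of C7 if the enolate reacts before it has relaxed from the conformation in which it is born. A partly stepwise cleavage of the doubly allylic C1–C6 bond could also erode the C8 configuration. Fallback (sets out from 21, returns at 25): the rearrangement is run as before, but as soon as 21 is consumed the enolate is silylated at −78 °C (Me3SiCl, Et3N) and the ten-membered trimethylsilyl enol ether F1 is isolated. MeLi in THF then releases the lithium enolate regiospecifically and without excess base, and this is alkylated with 22 in THF/DMPU at −78 °C to give 25. The enolate lifetime at ambient temperature is cut to a minimum, the lithium enolate of a β-alkoxy ketone is less prone to elimination, and the alkylation starts from a conformationally equilibrated enol derivative.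

**Step 11.** The most likely failures are addition along the axial trajectory, because the alkynyl nucleophile is small and chelation may be incomplete, and sigmatropic rearrangement of the benzyl-type ynol ether before it is reduced. Fallback (sets out from 13 and 12, returns at 20, and makes step 12 unnecessary): 13 is vinylated with butyl vinyl ether, Pd(OCOCF3)2 (divalent palladium) and 4,7-diphenyl-1,10-phenanthroline to 3,4-dimethoxybenzyl vinyl ether F2. Bromine at −78 °C gives the 1,2-dibromoethyl ether F3, and DBU eliminates HBr to the (Z)-2-bromovinyl ether F4. t-BuLi at −78 °C gives (Z)-2-(3,4-dimethoxybenzyloxy)vinyllithium F5, which is added to 12 in the presence of MgBr2·OEt2 to give 20 directly. The bulkier sp2 nucleophile prefers the equatorial trajectory even where chelation is weak, and no ynol ether is handled.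

**Step 15.** The most likely failure is hydride delivery without chelation (Felkin-type, anti to the C5–O bond), because the ten-membered ring may not let O5, the carbonyl and zinc become coplanar; this would reverse the C6 configuration. Fallback (sets out from 25, returns at 27): the other face is taken on purpose and C6 is inverted in the ring closure. A bulky non-chelating hydride (L-Selectride, THF, −78 °C) gives the 6β-hydroxy ester F6. Me3SiOTf/2,6-lutidine cleaves the tert-butyl ester to the 6β-hydroxy acid F7. Mitsunobu lactonisation (PPh3, DIAD, toluene, 0 °C) then closes the lactone by carboxylate displacement with inversion at C6, giving 27.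

**Step 20.** The most likely failures are poor facial selectivity, if the bias of the ring opposes the catalyst, and competing oxidation of the C4=C15 methylene. Fallback (sets out from 32, returns at 33): a halohydrin sequence, which ends with oxygen on the face opposite to the one an electrophile reaches first. NBS in aqueous acetone adds bromine to the more accessible face at C2 and water to the allylic C3 from the other side, giving the 2β-bromo-3α-hydroxy compound F8. DBU in CH2Cl2 then closes the epoxide with inversion at C2, giving 33.

**Step 21.** The most likely failure is incomplete discrimination between the two benzyl-type ethers, that is loss of the PMB ether together with the DMB ether. Fallback (sets out from 33, returns at 36): both ethers are removed on purpose with excess DDQ to give the 5,8-diol F9. The C8 hydroxyl lies between a methine and a methylene, whereas the C5 hydroxyl is flanked by the fully substituted C4 and the ring-fusion carbon C6. F9 is therefore acylated at O8 (methacrylic anhydride 1.05 equiv, 2,4,6-collidine, DMAP cat., CH2Cl2, −40 °C) to give 36 directly.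

## Further compounds

F1 | step 14 | ten-membered trimethylsilyl enol ether (C6–OSiMe3, C6=C7; 5α-OPMB, 8α-ODMB) | C1/C(C)=C/C=C\C(=C)[C@@H](OCc2ccc(OC)cc2)/C(O[Si](C)(C)C)=C/[C@H]1OCc3ccc(OC)c(OC)c3
F2 | step 11 | 3,4-dimethoxybenzyl vinyl ether | COc1ccc(COC=C)cc1OC
F3 | step 11 | 1,2-dibromoethyl 3,4-dimethoxybenzyl ether | COc1ccc(COC(Br)CBr)cc1OC
F4 | step 11 | (Z)-2-bromovinyl 3,4-dimethoxybenzyl ether | COc1ccc(CO/C=C\Br)cc1OC
F5 | step 11 | (Z)-2-(3,4-dimethoxybenzyloxy)vinyllithium | COc1ccc(CO/C=C\[Li])cc1OC
F6 | step 15 | 6β-hydroxy ester (C6 epimer of 26) | C1/C(C)=C/C=C\C(=C)[C@@H](OCc2ccc(OC)cc2)[C@H](O)[C@H](CC(=O)OC(C)(C)C)[C@H]1OCc3ccc(OC)c(OC)c3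
F7 | step 15 | 6β-hydroxy acid | C1/C(C)=C/C=C\C(=C)[C@@H](OCc2ccc(OC)cc2)[C@H](O)[C@H](CC(=O)O)[C@H]1OCc3ccc(OC)c(OC)c3
F8 | step 20 | 2β-bromo-3α-hydroxy 1β,10α-epoxide (bromohydrin) | C1[C@@]5(C)O[C@@H]5[C@H](Br)[C@@H](O)C(=C)[C@@H](OCc2ccc(OC)cc2)[C@H]4OC(=O)C(=C)[C@@H]4[C@H]1OCc3ccc(OC)c(OC)c3
F9 | step 21 | 5α,8α-diol bis-epoxide | C1[C@@]5(C)O[C@@H]5[C@H]6O[C@H]6C(=C)[C@@H](O)[C@H]4OC(=O)C(=C)[C@@H]4[C@H]1O
A1 | alternative 1 | trans,trans-lactone with C6 silyloxymethyl, C7 dithianyl side chain (C8 to C2) and C11 dimethylaminomethyl group | CC(C)(C)[Si](C)(C)OC[C@H]1OC(=O)[C@@H](CN(C)C)[C@@H]1C1(SCCCS1)C/C(C)=C/CO[Si](C)(C)C(C)(C)C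
A2 | alternative 1 | (S)-5-(tert-butyldimethylsilyloxymethyl)furan-2(5H)-one | CC(C)(C)[Si](C)(C)OC[C@H]1OC(=O)C=C1
A3 | alternative 1 | 2-lithio-2-[(E)-4-(tert-butyldimethylsilyloxy)-2-methylbut-2-enyl]-1,3-dithiane | [Li]C1(C/C(C)=C/CO[Si](C)(C)C(C)(C)C)SCCCS1
A4 | alternative 2 | 5-silyloxy-8-methacryloyloxy-germacra-1(10)E,2Z,4(15),11(13)-tetraen-6,12-olide | C=C(C)C(=O)O[C@H]1C/C(C)=C/C=C\C(=C)[C@@H](O[Si](C)(C)C(C)(C)C)[C@H]2OC(=O)C(=C)[C@@H]21
A5 | alternative 3 | ten-membered 1-hydroxy-10-silyloxy-2Z,4(15)-diene lactone (C1 epimeric to the target epoxide carbon) | C=C(C)C(=O)O[C@H]1C[C@@](C)(O[Si](CC)(CC)CC)[C@@H](O)/C=C\C(=C)[C@@H](O[Si](C)(C)C(C)(C)C)[C@H]2OC(=O)C(=C)[C@@H]21
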